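The route rests on disconnecting the C7–O bond of the threo 7,8-diol. The feature exploited is that C7, the benzylic carbon of the side chain, sits para to the diaryl ether oxygen of ring B and can therefore support a cation, while the oxygen on the adjacent C8, fixed by the chiral pool, can carry a carbonate placed to trap it. In a single operation a Lewis acid should turn a mixture of C7 epimers into one trans cyclic carbonate, making the C7–O bond, the dioxolanone ring and the C7 stereocentre. The precursor is the 7,8-bis(tert-butyl carbonate) of the 8R arylglycerol, with O9 and the ring A phenol masked as silyl ethers.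

Key step: step 10

Remark (labels): C7, C8 and C9 are the benzylic, central and terminal carbons of the propanetriol chain; ring A is the phenol-bearing ring of the biphenyl, ring B the 3,5-dimethoxyphenyl ring; the target is 7R,8R (threo).

Remark (abbreviation): Ar = 4-{[4-(tert-butyldimethylsilyloxy)-5-methoxy-[1,1'-biphenyl]-3-yl]oxy}-3,5-dimethoxyphenyl.

Remark (structures): the descriptors were checked and are consistent; the (R)-aldehyde delivers 8R, and the 4R,5R trans carbonate corresponds to the 7R,8R threo triol.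

Remark (precursor design): tert-butyl carbonates are placed only on O7 (leaving group) and O8 (nucleophile), each onto a single free hydroxyl, because exhaustive acylation of a free 1,2,3-triol with Boc2O/DMAP is prone to close cyclic carbonates with retention, and a carbonate on O9 could trap the cation in a six-membered mode.

Step 1
Reactants: 1 4-bromo-2,6-difluorobenzaldehyde
Product: 2 4-bromo-2-fluoro-6-methoxybenzaldehyde
Conditions: NaOMe (1.05 equiv), MeOH, 0 °C to 50 °C
Reagents that add atoms: sodium methoxide, C[O-].[Na+]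
Why: SNAr of one fluoride ortho to the formyl group by methoxide; the methoxy group that enters deactivates the ring towards a second substitution, so one equivalent should stop at monosubstitution.

Step 2
Reactants: 2 4-bromo-2-fluoro-6-methoxybenzaldehyde; 3 phenylboronic acid
Product: 4 3-fluoro-5-methoxy-[1,1'-biphenyl]-4-carbaldehyde
Conditions: Pd(PPh3)4 (3 mol%), K2CO3, 1,4-dioxane/H2O, 80 °C
Reagents that add atoms: none
Why: Suzuki–Miyaura coupling at the only C–Br bond present, which is activated by the para formyl group; placing it before the second bromoarene enters avoids any competition between two C–Br bonds.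

Step 3
Reactants: 4 3-fluoro-5-methoxy-[1,1'-biphenyl]-4-carbaldehyde; 5 4-bromo-2,6-dimethoxyphenol
Product: 6 3-(4-bromo-2,6-dimethoxyphenoxy)-5-methoxy-[1,1'-biphenyl]-4-carbaldehyde
Conditions: Cs2CO3, DMSO, 90 °C
Reagents that add atoms: none
Why: SNAr of the remaining fluoride, activated by the ortho formyl group, by the caesium phenoxide of 5; the C–Br bond of 5 is inert in the absence of a transition metal.

Step 4
Reactants: 6 3-(4-bromo-2,6-dimethoxyphenoxy)-5-methoxy-[1,1'-biphenyl]-4-carbaldehyde
Product: 8 3-(4-bromo-2,6-dimethoxyphenoxy)-5-methoxy-[1,1'-biphenyl]-4-ol, via aryl formate 7 (not isolated)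
Conditions: mCPBA, CH2Cl2, 0 °C to rt; extractive work-up; then K2CO3 (cat.), MeOH, rt
Reagents that add atoms: mCPBA, O=C(OO)c1cccc(Cl)c1
Why: Baeyer–Villiger oxidation of an electron-rich benzaldehyde (Dakin-type outcome), in which ring A with its two ortho oxygen donors should migrate in preference to hydride, followed by methanolysis of the aryl formate.

Step 5
Reactants: 8 3-(4-bromo-2,6-dimethoxyphenoxy)-5-methoxy-[1,1'-biphenyl]-4-ol
Product: 9 [3-(4-bromo-2,6-dimethoxyphenoxy)-5-methoxy-[1,1'-biphenyl]-4-yl]oxy(tert-butyl)dimethylsilane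
Conditions: TBSCl, imidazole, DMF, rt
Reagents that add atoms: tert-butyldimethylsilyl chloride, CC(C)(C)[Si](C)(C)Cl
Why: Silyl ether formation at the phenol, which removes the acidic proton before the lithiation and gives a group that should survive n-BuLi at −78 °C, aqueous acetic acid and BF3·OEt2 and is removed by fluoride at the end.

Step 6
Reactants: 9 [3-(4-bromo-2,6-dimethoxyphenoxy)-5-methoxy-[1,1'-biphenyl]-4-yl]oxy(tert-butyl)dimethylsilane; 10 (R)-2,2-dimethyl-1,3-dioxolane-4-carbaldehyde
Product: 13 tert-butyl Ar[(4R)-2,2-dimethyl-1,3-dioxolan-4-yl]methyl carbonate (C7 epimers), via aryllithium 11 (not isolated), via lithium alkoxide 12 (not isolated)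
Conditions: n-BuLi (1.05 equiv), THF, −78 °C; then 10, −78 °C; then Boc2O, −78 to 0 °C; aqueous NH4Cl
Reagents that add atoms: di-tert-butyl dicarbonate, CC(C)(C)OC(=O)OC(=O)OC(C)(C)C
Why: Bromine–lithium exchange, 1,2-addition of the aryllithium to the aldehyde and O-acylation of the lithium alkoxide in the same flask; C7 forms without useful control (the Felkin–Anh anti epimer should predominate) and both epimers are carried on, while the 8R centre comes unchanged from 10.

Step 7
Reactants: 13 tert-butyl Ar[(4R)-2,2-dimethyl-1,3-dioxolan-4-yl]methyl carbonate (C7 epimers)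
Product: 14 (2R)-1-Ar-2,3-dihydroxypropyl tert-butyl carbonate (C7 epimers)
Conditions: AcOH/H2O (4:1), 40 °C
Reagents that add atoms: none
Why: Acid-catalysed hydrolysis of the terminal isopropylidene acetal, under which a tert-butyl carbonate and an aryl silyl ether should persist and no base is present that could move the carbonate onto the freed hydroxyls.

Step 8
Reactants: 14 (2R)-1-Ar-2,3-dihydroxypropyl tert-butyl carbonate (C7 epimers)
Product: 15 (2R)-1-Ar-3-(tert-butyldiphenylsilyloxy)-2-hydroxypropyl tert-butyl carbonate (C7 epimers)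
Conditions: TBDPSCl (1.1 equiv), imidazole, CH2Cl2, 0 °C to rt
Reagents that add atoms: tert-butyldiphenylsilyl chloride, CC(C)(C)[Si](Cl)(c1ccccc1)c1ccccc1
Why: Silylation selective for the primary hydroxyl on steric grounds, giving at O9 a non-participating ether that should tolerate BF3·OEt2 at low temperature.

Step 9
Reactants: 15 (2R)-1-Ar-3-(tert-butyldiphenylsilyloxy)-2-hydroxypropyl tert-butyl carbonate (C7 epimers)
Product: 16 (2R)-1-Ar-3-(tert-butyldiphenylsilyloxy)propane-1,2-diyl di-tert-butyl bis(carbonate) (C7 epimers)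
Conditions: Boc2O (3 equiv), DMAP (0.2 equiv), MeCN, rt
Reagents that add atoms: di-tert-butyl dicarbonate, CC(C)(C)OC(=O)OC(=O)OC(C)(C)C
Why: DMAP-catalysed tert-butoxycarbonylation of the one remaining hydroxyl; a shift of the C7 carbonate to O8 would be harmless because both oxygens end as tert-butyl carbonates, and the configuration at C8 is not touched.

Step 10
Reactants: 16 (2R)-1-Ar-3-(tert-butyldiphenylsilyloxy)propane-1,2-diyl di-tert-butyl bis(carbonate) (C7 epimers)
Product: 17 (4R,5R)-4-Ar-5-[(tert-butyldiphenylsilyloxy)methyl]-1,3-dioxolan-2-one (trans)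
Conditions: BF3·OEt2 (0.5 equiv), CH2Cl2, −40 to 0 °C
Reagents that add atoms: none
Why: BF3 should bind the C7 carbonate and ionise the benzylic C7–O bond, the departing tert-butyl carbonate collapsing to CO2 and tert-butanol, to leave a planar cation stabilised by the para ether oxygen of ring B, so that both C7 epimers pass through one intermediate. The carbonyl oxygen of the C8 tert-butyl carbonate then attacks C7 and the resulting 2-tert-butoxy-1,3-dioxolan-2-ylium ion loses isobutene, which makes the capture irreversible; the closest known reaction type is the Lewis acid-mediated closure of tert-butyl carbonates or carbamates onto benzylic cations and epoxides to give cyclic carbonates or oxazolidinones. The one ring formed, the 1,3-dioxolan-2-one, closes in a 5-exo mode, the cationic carbon being conjugated with ring B outside the new ring. The new C7 stereocentre is controlled by the fixed 8R centre: in the closing five-membered ring the aryl group should settle anti to the CH2OSi group on C8, giving the 4R,5R trans carbonate, which is the threo 7R,8R diol. The step needs trans diastereoselectivity and ionisation at C7 ahead of tert-butyl loss from the C8 carbonate or proton loss from C8; the first is secured by the C8 centre acting on a free cation in a non-nucleophilic medium at low temperature, the second by the benzylic, para-oxygenated position of C7 and by the absence of any other carbonate or ester that could intercept the cation.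

Step 11
Reactants: 17 (4R,5R)-4-Ar-5-[(tert-butyldiphenylsilyloxy)methyl]-1,3-dioxolan-2-one (trans)
Product: 19 target, via desilylated cyclic carbonate 18 (not isolated)
Conditions: TBAF/AcOH (1:1), THF, rt; then K2CO3 (cat.), MeOH, rt
Reagents that add atoms: none
Why: Buffered fluoride desilylation of both silyl ethers followed by base-catalysed methanolysis of the cyclic carbonate (transesterification at the carbonyl carbon), so that the C7–O and C8–O bonds and both configurations are retained.

Compound list
1 | 4-bromo-2,6-difluorobenzaldehyde | O=Cc1c(F)cc(Br)cc1F | starting material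
2 | 4-bromo-2-fluoro-6-methoxybenzaldehyde | COc1cc(Br)cc(F)c1C=O | intermediate
3 | phenylboronic acid | OB(O)c1ccccc1 | starting material
4 | 3-fluoro-5-methoxy-[1,1'-biphenyl]-4-carbaldehyde | COc1cc(-c2ccccc2)cc(F)c1C=O | intermediate
5 | 4-bromo-2,6-dimethoxyphenol | COc1cc(Br)cc(OC)c1O | starting material
6 | 3-(4-bromo-2,6-dimethoxyphenoxy)-5-methoxy-[1,1'-biphenyl]-4-carbaldehyde | COc1cc(-c2ccccc2)cc(Oc2c(OC)cc(Br)cc2OC)c1C=O | intermediate
7 | 3-(4-bromo-2,6-dimethoxyphenoxy)-5-methoxy-[1,1'-biphenyl]-4-yl formate (not isolated) | COc1cc(-c2ccccc2)cc(Oc2c(OC)cc(Br)cc2OC)c1OC=O | intermediate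
8 | 3-(4-bromo-2,6-dimethoxyphenoxy)-5-methoxy-[1,1'-biphenyl]-4-ol | COc1cc(-c2ccccc2)cc(Oc2c(OC)cc(Br)cc2OC)c1O | intermediate
9 | [3-(4-bromo-2,6-dimethoxyphenoxy)-5-methoxy-[1,1'-biphenyl]-4-yl]oxy(tert-butyl)dimethylsilane | COc1cc(-c2ccccc2)cc(Oc2c(OC)cc(Br)cc2OC)c1O[Si](C)(C)C(C)(C)C | intermediate
10 | (R)-2,2-dimethyl-1,3-dioxolane-4-carbaldehyde | CC1(C)OC[C@H](C=O)O1 | starting material
11 | Ar–Li, the aryllithium from 9 (not isolated) | COc1cc(-c2ccccc2)cc(Oc2c(OC)cc([Li])cc2OC)c1O[Si](C)(C)C(C)(C)C | intermediate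
12 | lithium Ar[(4R)-2,2-dimethyl-1,3-dioxolan-4-yl]methanolate, C7 epimers (not isolated) | COc1cc(-c2ccccc2)cc(Oc2c(OC)cc(C(O[Li])[C@H]3COC(C)(C)O3)cc2OC)c1O[Si](C)(C)C(C)(C)C | intermediate
13 | tert-butyl Ar[(4R)-2,2-dimethyl-1,3-dioxolan-4-yl]methyl carbonate, C7 epimers | COc1cc(-c2ccccc2)cc(Oc2c(OC)cc(C(OC(=O)OC(C)(C)C)[C@H]3COC(C)(C)O3)cc2OC)c1O[Si](C)(C)C(C)(C)C | intermediate
14 | (2R)-1-Ar-2,3-dihydroxypropyl tert-butyl carbonate, C7 epimers | COc1cc(-c2ccccc2)cc(Oc2c(OC)cc(C(OC(=O)OC(C)(C)C)[C@H](O)CO)cc2OC)c1O[Si](C)(C)C(C)(C)C | intermediate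
15 | (2R)-1-Ar-3-(tert-butyldiphenylsilyloxy)-2-hydroxypropyl tert-butyl carbonate, C7 epimers | COc1cc(-c2ccccc2)cc(Oc2c(OC)cc(C(OC(=O)OC(C)(C)C)[C@H](O)CO[Si](c3ccccc3)(c3ccccc3)C(C)(C)C)cc2OC)c1O[Si](C)(C)C(C)(C)C | intermediate
16 | (2R)-1-Ar-3-(tert-butyldiphenylsilyloxy)propane-1,2-diyl di-tert-butyl bis(carbonate), C7 epimers (key-step precursor) | COc1cc(-c2ccccc2)cc(Oc2c(OC)cc(C(OC(=O)OC(C)(C)C)[C@H](OC(=O)OC(C)(C)C)CO[Si](c3ccccc3)(c3ccccc3)C(C)(C)C)cc2OC)c1O[Si](C)(C)C(C)(C)C | intermediate
17 | (4R,5R)-4-Ar-5-[(tert-butyldiphenylsilyloxy)methyl]-1,3-dioxolan-2-one, trans (key-step product) | COc1cc(-c2ccccc2)cc(Oc2c(OC)cc([C@H]3OC(=O)O[C@@H]3CO[Si](c4ccccc4)(c4ccccc4)C(C)(C)C)cc2OC)c1O[Si](C)(C)C(C)(C)C | intermediate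
18 | (4R,5R)-4-{4-[(4-hydroxy-5-methoxy-[1,1'-biphenyl]-3-yl)oxy]-3,5-dimethoxyphenyl}-5-(hydroxymethyl)-1,3-dioxolan-2-one (not isolated) | COc1cc(-c2ccccc2)cc(Oc2c(OC)cc([C@H]3OC(=O)O[C@@H]3CO)cc2OC)c1O | intermediate
19 | (1R,2R)-1-{4-[(4-hydroxy-5-methoxy-[1,1'-biphenyl]-3-yl)oxy]-3,5-dimethoxyphenyl}propane-1,2,3-triol | COc1cc(-c2ccccc2)cc(Oc2c(OC)cc([C@@H](O)[C@H](O)CO)cc2OC)c1O | target

Total step count: 11. Longest linear sequence: 11 steps (1 to 19).

Steps most likely to fail

1. Step 10. What may go wrong: loss of tert-butyl from the carbonates or loss of the C8 proton from the cation outruns the capture, or the ring closes by neighbouring-group displacement without a free cation, so that the two C7 epimers are not funnelled into one product. Fallback, which sets C7 by reagent control instead: setting out from 9, bromine–lithium exchange and addition to 10 with an aqueous quench would give the epimeric carbinol Ar[(4R)-2,2-dimethyl-1,3-dioxolan-4-yl]methanol F1. Dess–Martin periodinane would oxidise both epimers to the aryl ketone F2. LiBH(s-Bu)3 in THF at −78 °C should then deliver hydride under Felkin–Anh control to give the syn (7R,8R) alcohol F3. Aqueous acetic acid would remove the acetal to give the silyl-protected triol F4, and TBAF would free the phenol, coming back to the route at 19.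

2. Step 9. What may go wrong: slow acylation of the hindered secondary hydroxyl, with base-induced closure of O8 onto the neighbouring benzylic carbonate and loss of tert-butanol, which would fix C7 with retention as a cis/trans mixture. Fallback, which keeps any carbonate away from O8 during the acylation by using a methyl ether as the C7 leaving group: setting out from 9, exchange and addition to 10 as in step 6, but with alkoxide 12 methylated in the flask (MeI, DMPU, −78 °C to rt), would give the methyl ether (4R)-4-[Ar(methoxy)methyl]-2,2-dimethyl-1,3-dioxolane F5. Aqueous acetic acid would give the diol (2R)-3-Ar-3-methoxypropane-1,2-diol F6. TBDPSCl and imidazole would give the primary silyl ether F7, and Boc2O/DMAP the C8 tert-butyl carbonate F8. BF3·OEt2 would then ionise the benzylic methyl ether, and the same carbonate capture would come back to the route at 17.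

3. Step 3. What may go wrong: the hindered phenoxide adds too slowly to a fluoroarene whose formyl group is flanked and electronically damped by the ortho methoxy group, and the aldehyde degrades on prolonged heating. Fallback, which builds the diaryl ether on the more electrophilic difluoro ring by changing the order of the three ring A substitutions: setting out from 1, Suzuki–Miyaura coupling with 3 would give 3,5-difluoro-[1,1'-biphenyl]-4-carbaldehyde F9. SNAr with one equivalent of 5 (K2CO3, DMF, 60 °C) would give 3-(4-bromo-2,6-dimethoxyphenoxy)-5-fluoro-[1,1'-biphenyl]-4-carbaldehyde F10. NaOMe in MeOH would replace the last fluoride, coming back to the route at 6.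

Further compounds
F1 | step 10 | Ar[(4R)-2,2-dimethyl-1,3-dioxolan-4-yl]methanol, C7 epimers | COc1cc(-c2ccccc2)cc(Oc2c(OC)cc(C(O)[C@H]3COC(C)(C)O3)cc2OC)c1O[Si](C)(C)C(C)(C)C
F2 | step 10 | Ar[(4R)-2,2-dimethyl-1,3-dioxolan-4-yl]methanone | COc1cc(-c2ccccc2)cc(Oc2c(OC)cc(C(=O)[C@H]3COC(C)(C)O3)cc2OC)c1O[Si](C)(C)C(C)(C)C
F3 | step 10 | (R)-Ar[(4R)-2,2-dimethyl-1,3-dioxolan-4-yl]methanol | COc1cc(-c2ccccc2)cc(Oc2c(OC)cc([C@@H](O)[C@H]3COC(C)(C)O3)cc2OC)c1O[Si](C)(C)C(C)(C)C
F4 | step 10 | (1R,2R)-1-Ar-propane-1,2,3-triol | COc1cc(-c2ccccc2)cc(Oc2c(OC)cc([C@@H](O)[C@H](O)CO)cc2OC)c1O[Si](C)(C)C(C)(C)C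
F5 | step 9 | (4R)-4-[Ar(methoxy)methyl]-2,2-dimethyl-1,3-dioxolane, C7 epimers | COc1cc(-c2ccccc2)cc(Oc2c(OC)cc(C(OC)[C@H]3COC(C)(C)O3)cc2OC)c1O[Si](C)(C)C(C)(C)C
F6 | step 9 | (2R)-3-Ar-3-methoxypropane-1,2-diol, C7 epimers | COc1cc(-c2ccccc2)cc(Oc2c(OC)cc(C(OC)[C@H](O)CO)cc2OC)c1O[Si](C)(C)C(C)(C)C
F7 | step 9 | (2R)-1-Ar-3-(tert-butyldiphenylsilyloxy)-1-methoxypropan-2-ol, C7 epimers | COc1cc(-c2ccccc2)cc(Oc2c(OC)cc(C(OC)[C@H](O)CO[Si](c3ccccc3)(c3ccccc3)C(C)(C)C)cc2OC)c1O[Si](C)(C)C(C)(C)C
F8 | step 9 | tert-butyl (2R)-1-Ar-3-(tert-butyldiphenylsilyloxy)-1-methoxypropan-2-yl carbonate, C7 epimers | COc1cc(-c2ccccc2)cc(Oc2c(OC)cc(C(OC)[C@H](OC(=O)OC(C)(C)C)CO[Si](c3ccccc3)(c3ccccc3)C(C)(C)C)cc2OC)c1O[Si](C)(C)C(C)(C)C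
F9 | step 3 | 3,5-difluoro-[1,1'-biphenyl]-4-carbaldehyde | O=Cc1c(F)cc(-c2ccccc2)cc1F
F10 | step 3 | 3-(4-bromo-2,6-dimethoxyphenoxy)-5-fluoro-[1,1'-biphenyl]-4-carbaldehyde | COc1cc(Br)cc(OC)c1Oc1cc(-c2ccccc2)cc(F)c1C=O
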